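**Plan**

- Retrosynthetic cuts: O1–C8a (ring C), C4–C4a (ring A aryl Grignard onto a Weinreb amide), C2–C3 (Claisen acylation of an acetamide enolate by the ring B ester), Cα–Cβ of the side chain (aldol) and O4′–Cβ (phenol O-alkylation).
- Forward order: methyl syringate (ring B) is O-alkylated, the glycerol side chain is built by a boron aldol and locked as an acetonide; the ester is extended to a β-keto Weinreb amide, reduced, joined to ring A, and ring C is closed last; C4 oxidation and deprotection finish.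
- Stereochemistry: Cα (R) and Cβ (R) come from an Evans syn aldol under (4S)-4-benzyloxazolidin-2-one control; C2 (S) comes from transfer hydrogenation with RuCl[(S,S)-TsDPEN](p-cymene); the C4 carbinol is set by chelation-controlled reduction and erased on oxidation.
- Enabling feature: the ring C ether oxygen O1 lies between the benzylic stereocentre C2 and the aromatic carbon C8a of ring A, so forming O1–C8a on the arene closes ring C while all four bonds at C2 stay in place.

Key step: step 11

Remark: the chloroacetyl oxazolidinone and N-methoxy-N-methylacetamide are taken as purchasable reagents; methyl syringate replaces syringaldehyde because its ester survives the boron aldol and later supplies C2 as an acyl carbon.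

Notation: Cα = side-chain carbinol carbon, Cβ = side-chain ether carbon, Cγ = CH2OH. Ar* = 4-{[(4R,5R)-4-[4-(benzyloxy)phenyl]-2,2-dimethyl-1,3-dioxan-5-yl]oxy}-3,5-dimethoxyphenyl (ring B with the acetonide-protected side chain).

**Route**

Step 1
Reactants: 1 methyl syringate; 2 (4S)-4-benzyl-3-(chloroacetyl)-1,3-oxazolidin-2-one
Product: 3 aryloxyacetyl imide of methyl syringate
Conditions: K2CO3, NaI (cat.), MeCN, 60 °C
Reagents that add atoms: none
Why: Williamson-type SN2 O-alkylation of the hindered phenoxide by the activated α-chloro imide (iodide catalysis) should give the aryloxyacetyl imide, acyl transfer being reversible because the phenoxide is the better leaving group.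

Step 2
Reactants: 3 aryloxyacetyl imide; 4 4-(benzyloxy)benzaldehyde
Product: 6 (2S,3R)-syn aldol imide, via dibutylboron Z-enolate 5 (not isolated)
Conditions: Bu2BOTf, iPr2NEt, CH2Cl2, 0 °C; 4, −78 → 0 °C; then pH 7 buffer, MeOH, H2O2
Reagents that add atoms: none
Why: Evans syn aldol, in which the Z-boron enolate reacts through a Zimmerman–Traxler chair with one face shielded by the (4S)-benzyl group, should give the (2S,3R) adduct, which is the (αR,βR) threo arrangement of the target.

Step 3
Reactants: 6 (2S,3R)-syn aldol imide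
Product: 7 (1R,2R)-diol ester
Conditions: NaBH4, THF/H2O (4:1), 0 °C → rt
Reagents that add atoms: none
Why: Reductive cleavage of the N-acyl oxazolidinone by borohydride, whose exocyclic imide carbonyl is far more electrophilic than the aryl methyl ester, should release the primary alcohol and the recoverable auxiliary without touching either stereocentre.

Step 4
Reactants: 7 (1R,2R)-diol ester
Product: 8 acetonide ester Ar*–CO2Me
Conditions: Me2C(OMe)2, PPTS (cat.), CH2Cl2, rt
Reagents that add atoms: 2,2-dimethoxypropane, COC(C)(C)OC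
Why: Acid-catalysed transketalisation of the 1,3-diol gives the six-membered acetonide (aryl equatorial, aryloxy axial), which masks both side-chain hydroxyls for the organometallic, basic and oxidative steps ahead.

Step 5
Reactants: 8 acetonide ester; 9 N-methoxy-N-methylacetamide
Product: 11 β-keto Weinreb amide, via lithium amide enolate 10 (not isolated)
Conditions: 9, lithium diisopropylamide (3 equiv), THF, −78 °C; then 8, −78 → −20 °C; NH4Cl (aq)
Reagents that add atoms: none
Why: Crossed Claisen condensation, in which the amide enolate acylates at the aryl ester and the product is shielded from further attack as its own enolate, forms the C2–C3 bond and brings in C3 and C4 at the amide oxidation level.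

Step 6
Reactants: 11 β-keto Weinreb amide
Product: 12 (3S)-β-hydroxy Weinreb amide
Conditions: RuCl[(S,S)-TsDPEN](p-cymene) (2 mol %), HCO2H/Et3N (5:2), EtOAc, 35 °C
Reagents that add atoms: none
Why: Noyori asymmetric transfer hydrogenation delivers hydride and proton through a six-membered outer-sphere transition state with the aryl ring lying against the η6-arene, so the (S,S) ligand should give the S carbinol (the sense in which acetophenone gives (S)-1-phenylethanol), which sets C2.

Step 7
Reactants: 13 5-bromoresorcinol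
Product: 14 1,3-bis(benzyloxy)-5-bromobenzene
Conditions: BnBr, K2CO3, DMF, 50 °C
Reagents that add atoms: benzyl bromide, BrCc1ccccc1
Why: Williamson ether synthesis on both phenols installs hydrogenolysable groups that match the benzyl ether of the side chain.

Step 8
Reactants: 14 1,3-bis(benzyloxy)-5-bromobenzene
Product: 15 1,5-bis(benzyloxy)-3-bromo-2-iodobenzene
Conditions: NIS, TFA (cat.), MeCN, rt
Reagents that add atoms: N-iodosuccinimide, O=C1CCC(=O)N1I
Why: Electrophilic aromatic iodination should go para to one benzyloxy group and ortho to the other (next to bromine), as is usual for 1-bromo-3,5-dialkoxybenzenes, the site between the two benzyloxy groups being ortho to both and more congested.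

Step 9
Reactants: 15 1,5-bis(benzyloxy)-3-bromo-2-iodobenzene; 12 (3S)-β-hydroxy Weinreb amide
Product: 17 (3S)-β-hydroxy ketone, via arylmagnesium chloride 16 (not isolated)
Conditions: 15 (2.6 equiv), iPrMgCl·LiCl (2.5 equiv), THF, −40 °C; then 12, −40 → 0 °C; NH4Cl (aq)
Reagents that add atoms: none
Why: Knochel iodine–magnesium exchange is selective for iodide over bromide and gives an ortho-bromoaryl Grignard reagent that is stable below 0 °C, of which one equivalent deprotonates the hydroxyl and a second adds to the Weinreb amide to form a chelated tetrahedral adduct that collapses to the ketone only on work-up, so C4–C4a forms without over-addition and C2 is untouched.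

Step 10
Reactants: 17 (3S)-β-hydroxy ketone
Product: 18 (1R,3S)-syn-1,3-diol
Conditions: Et2BOMe, THF/MeOH (4:1), −78 °C; NaBH4, −78 → −40 °C; MeOH co-evaporation
Reagents that add atoms: none
Why: Narasaka–Prasad reduction, in which external hydride attacks the diethylboron chelate of the β-hydroxy ketone axially, should give the 1,3-syn diol (new carbinol R) and removes the retro-aldol-prone ketone before the basic cyclisation; this centre is erased again in step 12.

Step 11
Reactants: 18 (1R,3S)-syn-1,3-diol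
Product: 19 (2S,4R)-flavan-4-ol
Conditions: CuI (10 mol %), 3,4,7,8-tetramethyl-1,10-phenanthroline (20 mol %), Cs2CO3, toluene (0.02 M), 110 °C, Ar
Reagents that add atoms: none
Why: Cs2CO3 generates the alkoxide of the ring B carbinol on phenanthroline-bound monovalent copper, the metal inserts into the neighbouring C8a–Br bond, and C–O reductive elimination from the resulting trivalent copper aryl alkoxide forms O1–C8a and returns the catalyst. The closest known reaction type is the copper-catalysed intramolecular Ullmann-type O-arylation of secondary alcohols by aryl bromides that gives 2-substituted chromans. Ring C closes as a six-membered ring by attack of the tethered oxygen on the arene carbon through a seven-membered metallacycle (exo with respect to the C–Br bond). No stereocentre is created: the C2–O bond is never broken, so C2 stays S, and the C4 carbinol is a spectator. The step needs selectivity between the two hydroxyls and freedom from carbinol oxidation: the C4 hydroxyl could only close a four-membered ring, copper alkoxides are slow to undergo β-hydride elimination, and keeping C4 at the alcohol level leaves no retro-aldol or elimination pathway under the carbonate base. High dilution disfavours intermolecular etherification.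

Step 12
Reactants: 19 (2S,4R)-flavan-4-ol
Product: 20 protected (2S)-flavanone
Conditions: Dess–Martin periodinane, NaHCO3, CH2Cl2, 0 °C → rt
Reagents that add atoms: none
Why: Dess–Martin oxidation of the only free hydroxyl under buffered, near-neutral conditions should give the C4 ketone without opening ring C to the chalcone, so C2 stays S.

Step 13
Reactants: 20 protected (2S)-flavanone
Product: 21 flavanone side-chain diol
Conditions: AcOH/THF/H2O (3:1:1), 40 °C
Reagents that add atoms: none
Why: Acid-catalysed acetal hydrolysis releases the 1,3-diol, while the weak acid and the cation-destabilising β-aryloxy group should keep the benzylic Cα centre from ionising and the benzyl ethers and flavanone are stable.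

Step 14
Reactants: 21 flavanone side-chain diol
Product: 22 target flavanone
Conditions: H2 (1 atm), 10% Pd/C, EtOAc/MeOH (1:1), rt
Reagents that add atoms: none
Why: Catalytic hydrogenolysis cleaves the three aryl benzyl ethers much faster than the benzylic Cα–OH or C2–O1 bonds, so stopping after three equivalents of hydrogen should give the target.

**Compound list**

1 | methyl syringate (methyl 4-hydroxy-3,5-dimethoxybenzoate) | COC(=O)c1cc(OC)c(O)c(OC)c1 | starting material
2 | (4S)-4-benzyl-3-(chloroacetyl)-1,3-oxazolidin-2-one | O=C(CCl)N1[C@@H](Cc2ccccc2)COC1=O | starting material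
3 | methyl 4-{2-[(4S)-4-benzyl-2-oxo-1,3-oxazolidin-3-yl]-2-oxoethoxy}-3,5-dimethoxybenzoate | COC(=O)c1cc(OC)c(OCC(=O)N2[C@@H](Cc3ccccc3)COC2=O)c(OC)c1 | intermediate
4 | 4-(benzyloxy)benzaldehyde | O=Cc1ccc(OCc2ccccc2)cc1 | starting material
5 | dibutylboron (Z)-enolate of 3 | CCCCB(CCCC)O/C(=C\Oc1c(OC)cc(cc1OC)C(=O)OC)N1[C@@H](Cc2ccccc2)COC1=O | intermediate
6 | methyl 4-{[(2S,3R)-1-[(4S)-4-benzyl-2-oxo-1,3-oxazolidin-3-yl]-3-[4-(benzyloxy)phenyl]-3-hydroxy-1-oxopropan-2-yl]oxy}-3,5-dimethoxybenzoate | COC(=O)c1cc(OC)c(O[C@H](C(=O)N2[C@@H](Cc3ccccc3)COC2=O)[C@H](O)c2ccc(OCc3ccccc3)cc2)c(OC)c1 | intermediate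
7 | methyl 4-{[(1R,2R)-1-[4-(benzyloxy)phenyl]-1,3-dihydroxypropan-2-yl]oxy}-3,5-dimethoxybenzoate | COC(=O)c1cc(OC)c(O[C@H](CO)[C@H](O)c2ccc(OCc3ccccc3)cc2)c(OC)c1 | intermediate
8 | methyl 4-{[(4R,5R)-4-[4-(benzyloxy)phenyl]-2,2-dimethyl-1,3-dioxan-5-yl]oxy}-3,5-dimethoxybenzoate (Ar*–CO2Me) | COC(=O)c1cc(OC)c(O[C@@H]2COC(C)(C)O[C@@H]2c2ccc(OCc3ccccc3)cc2)c(OC)c1 | intermediate
9 | N-methoxy-N-methylacetamide | CC(=O)N(C)OC | starting material
10 | lithium enolate of 9 | [Li]OC(=C)N(C)OC | intermediate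
11 | 3-Ar*-N-methoxy-N-methyl-3-oxopropanamide | CON(C)C(=O)CC(=O)c1cc(OC)c(O[C@@H]2COC(C)(C)O[C@@H]2c2ccc(OCc3ccccc3)cc2)c(OC)c1 | intermediate
12 | (3S)-3-Ar*-3-hydroxy-N-methoxy-N-methylpropanamide | CON(C)C(=O)C[C@H](O)c1cc(OC)c(O[C@@H]2COC(C)(C)O[C@@H]2c2ccc(OCc3ccccc3)cc2)c(OC)c1 | intermediate
13 | 5-bromoresorcinol (5-bromobenzene-1,3-diol) | Oc1cc(O)cc(Br)c1 | starting material
14 | 1,3-bis(benzyloxy)-5-bromobenzene | Brc1cc(OCc2ccccc2)cc(OCc2ccccc2)c1 | intermediate
15 | 1,5-bis(benzyloxy)-3-bromo-2-iodobenzene | Ic1c(Br)cc(OCc2ccccc2)cc1OCc1ccccc1 | intermediate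
16 | [2,4-bis(benzyloxy)-6-bromophenyl]magnesium chloride | Cl[Mg]c1c(Br)cc(OCc2ccccc2)cc1OCc1ccccc1 | intermediate
17 | (3S)-1-[2,4-bis(benzyloxy)-6-bromophenyl]-3-Ar*-3-hydroxypropan-1-one | O=C(C[C@H](O)c1cc(OC)c(O[C@@H]2COC(C)(C)O[C@@H]2c2ccc(OCc3ccccc3)cc2)c(OC)c1)c1c(Br)cc(OCc2ccccc2)cc1OCc1ccccc1 | intermediate
18 | (1R,3S)-1-[2,4-bis(benzyloxy)-6-bromophenyl]-3-Ar*-propane-1,3-diol (1,3-syn) | O[C@H](C[C@H](O)c1cc(OC)c(O[C@@H]2COC(C)(C)O[C@@H]2c2ccc(OCc3ccccc3)cc2)c(OC)c1)c1c(Br)cc(OCc2ccccc2)cc1OCc1ccccc1 | intermediate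
19 | (2S,4R)-5,7-bis(benzyloxy)-2-Ar*-3,4-dihydro-2H-chromen-4-ol (2,4-trans) | O[C@@H]1C[C@@H](c2cc(OC)c(O[C@@H]3COC(C)(C)O[C@@H]3c3ccc(OCc4ccccc4)cc3)c(OC)c2)Oc2cc(OCc3ccccc3)cc(OCc3ccccc3)c21 | intermediate
20 | (2S)-5,7-bis(benzyloxy)-2-Ar*-2,3-dihydro-4H-chromen-4-one | O=C1C[C@@H](c2cc(OC)c(O[C@@H]3COC(C)(C)O[C@@H]3c3ccc(OCc4ccccc4)cc3)c(OC)c2)Oc2cc(OCc3ccccc3)cc(OCc3ccccc3)c21 | intermediate
21 | (2S)-5,7-bis(benzyloxy)-2-(4-{[(1R,2R)-1-[4-(benzyloxy)phenyl]-1,3-dihydroxypropan-2-yl]oxy}-3,5-dimethoxyphenyl)-2,3-dihydro-4H-chromen-4-one | O=C1C[C@@H](c2cc(OC)c(O[C@H](CO)[C@H](O)c3ccc(OCc4ccccc4)cc3)c(OC)c2)Oc2cc(OCc3ccccc3)cc(OCc3ccccc3)c21 | intermediate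
22 | (2S)-5,7-dihydroxy-2-(4-{[(1R,2R)-1,3-dihydroxy-1-(4-hydroxyphenyl)propan-2-yl]oxy}-3,5-dimethoxyphenyl)-2,3-dihydro-4H-chromen-4-one | COc1cc([C@@H]2CC(=O)c3c(O)cc(O)cc3O2)cc(OC)c1O[C@H](CO)[C@H](O)c1ccc(O)cc1 | target

**Step count**

Total: 14 steps. Longest linear sequence: 12 steps (steps 1–6 and 9–14); ring A is prepared in two steps (7 and 8) and joins at step 9.

**Steps most likely to fail**

Step 11. The copper alkoxide may fail to engage the electron-rich C–Br bond, turnover may stall through chelation by the neighbouring C4 alkoxide, or the bromide may be reduced while a carbinol is oxidised. The fallback sets out from 18, returns at 19, and closes the ring on a substrate with a single free hydroxyl under palladium catalysis. Compound 18 is silylated at the less hindered ring B carbinol (TESCl, imidazole, CH2Cl2, −20 °C) to the mono-triethylsilyl ether F1. The ring A carbinol is then capped (TBSOTf, 2,6-lutidine) to give the mixed bis-silyl ether F2. The triethylsilyl group is removed selectively (HF·pyridine, pyridine, THF, 0 °C) to give the C4-O-silyl alcohol F3. This is cyclised with Pd(OAc)2, 2-(di-tert-butylphosphino)-1,1'-binaphthyl and Cs2CO3 in toluene at 80 °C to the 4-O-silyl flavan F4, and Bu4NF in THF then gives 19.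

Step 9. Addition of the doubly ortho-substituted arylmagnesium to the amide may be slow, and on warming the reagent may lose magnesium halide to an aryne. The fallback sets out from 12, returns at 17, and replaces the amide by an aldehyde electrophile. Compound 12 is silylated (TBSOTf, 2,6-lutidine) to the silyl ether F5 and reduced (i-Bu2AlH, THF, −78 °C) to the β-silyloxy aldehyde F6. This takes up 16 at −40 °C to give the carbinol F7 as both C1 epimers. Dess–Martin oxidation gives the β-silyloxy ketone F8, and HF·pyridine in THF releases 17.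

Step 6. Hydride transfer to the electron-rich aryl ketone may be slow and its facial selectivity incomplete. The fallback sets out from 8, returns at 12, and lets the auxiliary already used for the side chain control C2. Ester 8 is reduced (i-Bu2AlH, CH2Cl2, −78 °C) to the benzylic alcohol F9 and oxidised (MnO2, CH2Cl2) to the aldehyde F10. An Evans syn aldol with the dibutylboron enolate of 2 gives the (2S,3R)-chlorohydrin imide F11. Zinc dust in AcOH/THF removes chlorine to give the (3S)-β-hydroxy imide F12, and transamination with Me3Al and MeNH(OMe)·HCl gives 12.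

Further compounds

F1 | step 11 | (1R,3S)-1-[2,4-bis(benzyloxy)-6-bromophenyl]-3-Ar*-3-[(triethylsilyl)oxy]propan-1-ol | O[C@H](C[C@H](O[Si](CC)(CC)CC)c1cc(OC)c(O[C@@H]2COC(C)(C)O[C@@H]2c2ccc(OCc3ccccc3)cc2)c(OC)c1)c1c(Br)cc(OCc2ccccc2)cc1OCc1ccccc1
F2 | step 11 | (1R,3S)-1-[2,4-bis(benzyloxy)-6-bromophenyl]-3-Ar*-1-[(tert-butyldimethylsilyl)oxy]-3-[(triethylsilyl)oxy]propane | CC(C)(C)[Si](C)(C)O[C@H](C[C@H](O[Si](CC)(CC)CC)c1cc(OC)c(O[C@@H]2COC(C)(C)O[C@@H]2c2ccc(OCc3ccccc3)cc2)c(OC)c1)c1c(Br)cc(OCc2ccccc2)cc1OCc1ccccc1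
F3 | step 11 | (1S,3R)-3-[2,4-bis(benzyloxy)-6-bromophenyl]-1-Ar*-3-[(tert-butyldimethylsilyl)oxy]propan-1-ol | CC(C)(C)[Si](C)(C)O[C@H](C[C@H](O)c1cc(OC)c(O[C@@H]2COC(C)(C)O[C@@H]2c2ccc(OCc3ccccc3)cc2)c(OC)c1)c1c(Br)cc(OCc2ccccc2)cc1OCc1ccccc1
F4 | step 11 | (2S,4R)-5,7-bis(benzyloxy)-2-Ar*-4-[(tert-butyldimethylsilyl)oxy]-3,4-dihydro-2H-chromene | CC(C)(C)[Si](C)(C)O[C@@H]1C[C@@H](c2cc(OC)c(O[C@@H]3COC(C)(C)O[C@@H]3c3ccc(OCc4ccccc4)cc3)c(OC)c2)Oc2cc(OCc3ccccc3)cc(OCc3ccccc3)c21
F5 | step 9 | (3S)-3-Ar*-3-[(tert-butyldimethylsilyl)oxy]-N-methoxy-N-methylpropanamide | CON(C)C(=O)C[C@H](O[Si](C)(C)C(C)(C)C)c1cc(OC)c(O[C@@H]2COC(C)(C)O[C@@H]2c2ccc(OCc3ccccc3)cc2)c(OC)c1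
F6 | step 9 | (3S)-3-Ar*-3-[(tert-butyldimethylsilyl)oxy]propanal | O=CC[C@H](O[Si](C)(C)C(C)(C)C)c1cc(OC)c(O[C@@H]2COC(C)(C)O[C@@H]2c2ccc(OCc3ccccc3)cc2)c(OC)c1
F7 | step 9 | (3S)-1-[2,4-bis(benzyloxy)-6-bromophenyl]-3-Ar*-3-[(tert-butyldimethylsilyl)oxy]propan-1-ol (both C1 epimers) | OC(C[C@H](O[Si](C)(C)C(C)(C)C)c1cc(OC)c(O[C@@H]2COC(C)(C)O[C@@H]2c2ccc(OCc3ccccc3)cc2)c(OC)c1)c1c(Br)cc(OCc2ccccc2)cc1OCc1ccccc1
F8 | step 9 | (3S)-1-[2,4-bis(benzyloxy)-6-bromophenyl]-3-Ar*-3-[(tert-butyldimethylsilyl)oxy]propan-1-one | O=C(C[C@H](O[Si](C)(C)C(C)(C)C)c1cc(OC)c(O[C@@H]2COC(C)(C)O[C@@H]2c2ccc(OCc3ccccc3)cc2)c(OC)c1)c1c(Br)cc(OCc2ccccc2)cc1OCc1ccccc1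
F9 | step 6 | Ar*-methanol | OCc1cc(OC)c(O[C@@H]2COC(C)(C)O[C@@H]2c2ccc(OCc3ccccc3)cc2)c(OC)c1
F10 | step 6 | Ar*-carbaldehyde (4-{[(4R,5R)-4-[4-(benzyloxy)phenyl]-2,2-dimethyl-1,3-dioxan-5-yl]oxy}-3,5-dimethoxybenzaldehyde) | O=Cc1cc(OC)c(O[C@@H]2COC(C)(C)O[C@@H]2c2ccc(OCc3ccccc3)cc2)c(OC)c1
F11 | step 6 | (4S)-4-benzyl-3-[(2S,3R)-2-chloro-3-hydroxy-3-Ar*-propanoyl]-1,3-oxazolidin-2-one | Cl[C@H](C(=O)N1[C@@H](Cc2ccccc2)COC1=O)[C@H](O)c1cc(OC)c(O[C@@H]2COC(C)(C)O[C@@H]2c2ccc(OCc3ccccc3)cc2)c(OC)c1
F12 | step 6 | (4S)-4-benzyl-3-[(3S)-3-hydroxy-3-Ar*-propanoyl]-1,3-oxazolidin-2-one | O=C(C[C@H](O)c1cc(OC)c(O[C@@H]2COC(C)(C)O[C@@H]2c2ccc(OCc3ccccc3)cc2)c(OC)c1)N1[C@@H](Cc2ccccc2)COC1=O
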